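(The numbers in the tables come from a simulation for an exercise.)

Two constants read from the earlier runs will serve for this flask.

| setting | south-west | north-west | flask |
|---|---|---|---|
| J | 0.14 M | 0.22 M | 0.10 M |
| E | 4.7 mM (held) | 4.7 mM (held) | 4.7 mM (held) |
| remark | run made earlier | run made earlier |  |
| time |  |  | 2.0 h |

| run | time / h | Q / % | J / % |
|---|---|---|---|
| south-west | 0.333 | 22.1 | 78.2 |
| south-west | 0.833 | 51.6 | 48.8 |
| south-west | 1.50 | 77.8 | 21.7 |
| south-west | 2.50 | 93.8 | 4.6 |
| north-west | 0.667 | 33.0 | 66.7 |
| north-west | 1.33 | 60.0 | 38.9 |
| north-west | 2.00 | 80.8 | 18.6 |
| north-west | 2.50 | 90.2 | 9.7 |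

(standard deviation of a reading: 0.3 percentage points)

- the earlier runs were read with a standard deviation of 0.3 percentage points
- at the start none of E is in solution

- grey: doubling the transfer coefficient of E, all else as stated
- teal: doubling the saturation concentration of E, all else as stated

1. Q at 2.0 h, in percent of the J charged
2. the change that raises the amount of Q at 2.0 h, in percent of the J charged most ("none" if none brings more than 2 percentage points) (grey / teal / none)
3. amount of Q at 2.0 h, in percent of the J charged, after teal

Take plain first-order loss of J as the zero of your scale: the percentage left at a given time would then not depend on the charge. Yet at 2.50 h the south-west run keeps 4.6% of its J and the north-west run 9.7%, so the richer run lags. I read this as dissolved E arriving by a transfer with a ceiling, and write the elapsed time as two terms: J consumed divided by a ceiling rate, plus a fixed time for each factor e by which J falls. The two last readings, one equation each, give a ceiling of 0.161 M h⁻¹ and an e-fold time, the pseudo-first-order time of J when J is dilute, of 0.542 h.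

Solving these two terms for this flask at 2.0 h, you find 7.19% of J left, so Q is 92.8%. Teal doubles the supply at every J, so both terms halve and the flask runs as if given twice the time: Q 99.8%. Grey halves the first term too, but how far it shortens the second these two runs do not show: with the second term unchanged Q is 95.6%, which I take as a low end for grey, less than teal, and with the second term halved as well grey equals teal, so I commit to teal.

The forecast, “Teal is best”, gave 92.4% (91% to 93.6%), and 99.7% after teal (99% to 100%). The flask gives 92.3%, and 99.1% after teal, a gain of 6.8 percentage points against 4.8 points for grey.

    E ⇌ X, rate k1*(csat - [X]) (kL = 0.580 min⁻¹)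
    Q → G (k = 7.90 × 10⁻⁵ min⁻¹)
    X → D (k = 0.290 min⁻¹)
    J + X → Q (k = 9.90 M⁻¹ min⁻¹)

In this flask J met X, the dissolved E, which stood at 33.9% of saturation at 0.200 h and 47.9% at 1.00 h, when 71% of the turnover of J with X up to 2.0 h lay behind it. X also went on to D, which reached 0.0771 M at 2.00 h, and G stood at 0.560%, the half-life of Q being longer than the run. The two constants put the simulated 7.2% of J in this flask at 2.01 h, and the simulated 62% at 0.495 h for the same flask read at 30 min, where Q is 37.9%.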